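**Retrosynthetic overview**
- The furan C5–aryl bond is cut last: one-pot C–H borylation/Suzuki coupling of a 3-substituted furyl ester with unprotected 2-bromohydroquinone.
- The ester C–O bond is the key disconnection: a dynamic kinetic esterification of the racemic furyl carbinol with an activated (R)-2-methylbutanoic acid forms it and sets the carbinol centre.
- The racemic carbinol comes from furan-3-carbaldehyde by α-selective prenylation.
- No ring is built: the furan and the benzene ring are both bought and are joined in the last step.

Assumption: (R)-2-methylbutanoic acid is bought as the single enantiomer (≥98% ee). The sense of induction of (R)-BTM (the (R)-carbinol reacts faster) is taken from aryl alkyl carbinol precedent and is to be confirmed on the first run; (S)-BTM is used if it is reversed.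

**Step 1**
Reactants: 1 (2R)-2-methylbutanoic acid; 2 isopropyl chloroformate
Product: 3 (2R)-2-methylbutanoic propan-2-yl carbonic anhydride (isopropyl (R)-2-methylbutanoyl carbonate), kept as a toluene solution
Conditions: N-methylmorpholine (1.0 equiv), toluene, −10 °C, 30 min; filter under Ar
Reagents that add atoms: none
Why: Mixed carbonic anhydride formation (carboxylate acylation by the chloroformate) is fast at −10 °C, and a weak tertiary amine does not enolise the α-stereocentre.

**Step 2**
Reactants: 4 furan-3-carbaldehyde; 5 1-chloro-3-methylbut-2-ene (prenyl chloride)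
Product: 7 rac-1-(furan-3-yl)-4-methylpent-3-en-1-ol, via prenylbarium chloride 6 (not isolated)
Conditions: BaI2 (1.6 equiv), Li(C12H10) (lithium biphenylide, 3.2 equiv), THF, rt; then 5 (1.5 equiv), −78 °C; then 4, −78 °C, 30 min; H2O quench
Reagents that add atoms: none
Why: Yamamoto-type allylbarium carbonyl allylation takes place at the unsubstituted α-carbon without allylic transposition, giving the linear prenyl carbinol; the new stereocentre is formed racemic here and is set in step 3.

**Step 3**
Reactants: 7 rac-1-(furan-3-yl)-4-methylpent-3-en-1-ol; 3 isopropyl (R)-2-methylbutanoyl carbonate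
Product: 8 (1R)-1-(furan-3-yl)-4-methylpent-3-en-1-yl (2R)-2-methylbutanoate
Conditions: Ru(CO)2Cl(η5-C5Ph5) (5 mol %), KOtBu (6 mol %), (R)-BTM (5 mol %), 3 (1.5 equiv, syringe pump, 8 h), 4 Å MS, toluene/tert-amyl alcohol 1:1, 10 °C → rt
Reagents that add atoms: none
Why: Proposed new method: a dual-catalytic dynamic kinetic esterification that transfers a stereogenic α-branched acyl group, in which the ruthenium alkoxide of 7 racemises the carbinol by reversible β-hydride elimination/re-insertion through a ruthenium-bound ketone while (R)-BTM is acylated at the acyl carbonyl of 3 (the expelled isopropyl carbonate loses CO2 and acts as the base, so no carboxylic acid is formed to poison the ruthenium alkoxide) and the N-acyl isothiouronium ion acylates only the (R)-alcohol, whose furan π-face stacks on the cationic catalyst as an aryl group does, so the ester C–O bond is formed and the carbinol centre is set as (R) under catalyst control, the Me/Et difference at the acyl α-centre being too small to override it and that centre not being enolised; the closest known reaction types are the non-enzymatic ruthenium/chiral-DMAP dynamic kinetic resolution of aryl alkyl carbinols with acetyl isopropyl carbonate and the isothiourea-catalysed kinetic resolution of benzylic alcohols with isobutyric anhydride.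

**Step 4**
Reactants: 8 (1R)-1-(furan-3-yl)-4-methylpent-3-en-1-yl (2R)-2-methylbutanoate; 9 bis(pinacolato)diboron; 10 2-bromobenzene-1,4-diol
Product: 12 (1R)-1-[5-(2,5-dihydroxyphenyl)furan-3-yl]-4-methylpent-3-en-1-yl (2R)-2-methylbutanoate, via furyl pinacolboronate 11 (not isolated)
Conditions: [Ir(OMe)(cod)]2 (1.5 mol %), dtbpy (3 mol %), 9 (0.55 equiv), THF, 25 °C, 6 h; then 10 (1.1 equiv), Pd(OAc)2 (3 mol %), SPhos (6 mol %), degassed aq K3PO4 (3 equiv), 45 °C, 4 h, Ar; acidify to pH 5
Reagents that add atoms: none
Why: Hartwig–Miyaura C–H borylation is sterically controlled and takes the α-C–H remote from the branched 3-substituent (C5), and the Suzuki–Miyaura coupling of the 2-furyl boronate under Pd(OAc)2/SPhos tolerates free phenols and touches neither stereocentre.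

**Compound list**
1 | (2R)-2-methylbutanoic acid | CC[C@@H](C)C(=O)O | starting material
2 | isopropyl chloroformate (propan-2-yl carbonochloridate) | CC(C)OC(=O)Cl | starting material
3 | (2R)-2-methylbutanoic propan-2-yl carbonic anhydride | CC[C@@H](C)C(=O)OC(=O)OC(C)C | intermediate
4 | furan-3-carbaldehyde | O=Cc1ccoc1 | starting material
5 | 1-chloro-3-methylbut-2-ene (prenyl chloride) | CC(C)=CCCl | starting material
6 | prenylbarium chloride | CC(C)=CC[Ba]Cl | intermediate (not isolated)
7 | rac-1-(furan-3-yl)-4-methylpent-3-en-1-ol | CC(C)=CCC(O)c1ccoc1 | intermediate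
8 | (1R)-1-(furan-3-yl)-4-methylpent-3-en-1-yl (2R)-2-methylbutanoate | CC[C@@H](C)C(=O)O[C@H](CC=C(C)C)c1ccoc1 | intermediate
9 | bis(pinacolato)diboron | CC1(C)OB(OC1(C)C)B1OC(C)(C)C(C)(C)O1 | starting material
10 | 2-bromobenzene-1,4-diol (bromohydroquinone) | Oc1ccc(O)c(Br)c1 | starting material
11 | (1R)-4-methyl-1-[5-(4,4,5,5-tetramethyl-1,3,2-dioxaborolan-2-yl)furan-3-yl]pent-3-en-1-yl (2R)-2-methylbutanoate | CC[C@@H](C)C(=O)O[C@H](CC=C(C)C)c1coc(B2OC(C)(C)C(C)(C)O2)c1 | intermediate (not isolated)
12 | (1R)-1-[5-(2,5-dihydroxyphenyl)furan-3-yl]-4-methylpent-3-en-1-yl (2R)-2-methylbutanoate | CC[C@@H](C)C(=O)O[C@H](CC=C(C)C)c1coc(-c2cc(O)ccc2O)c1 | target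

**Step count**
Total: 4 steps. Longest linear sequence: 3 steps (4 → 7 → 8 → 12); step 1 is a one-step side branch.

**Steps most likely to fail**

Step 3 (the proposed new esterification). The likely failure modes are attack of the catalyst at the carbonate carbonyl of 3 instead of the hindered acyl carbonyl, slow racemisation, and low selectivity for a 3-furyl group. The minor (1S) product is a diastereomer of 8 and can be removed by chromatography. The fallback uses known chemistry only, sets out from 4 and comes back at 8. Brown allylboration of 4 with (+)-Ipc2B(allyl) (from (+)-Ipc2BOMe and allylMgBr; the reagent enantiomer that gives (R)-1-phenylbut-3-en-1-ol from benzaldehyde) in Et2O at −78 °C with ethanolamine work-up gives (1R)-1-(furan-3-yl)but-3-en-1-ol F2. Steglich esterification of F2 with 1 (DCC, catalytic DMAP, CH2Cl2, 0 °C → rt) gives (1R)-1-(furan-3-yl)but-3-en-1-yl (2R)-2-methylbutanoate F3. Cross-metathesis of F3 with excess 2-methylbut-2-ene (second-generation Grubbs catalyst, RuCl2(=CHPh)(PCy3)(SIMes), 3 mol %, CH2Cl2, 40 °C) then gives 8.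

Step 2 (α-selective prenylation). The risks are incomplete activation of the barium and some γ-adduct (the reverse-prenyl carbinol). The fallback sets out from 4 and comes back at 7. Addition of allylMgBr to 4 in THF at −78 °C gives rac-1-(furan-3-yl)but-3-en-1-ol F1. Cross-metathesis of F1 with excess 2-methylbut-2-ene under the same ruthenium catalyst gives 7.

Step 4 (one-pot borylation/coupling with the free hydroquinone). The risks are oxidation of the hydroquinone under basic conditions, which poisons zerovalent palladium, protodeboronation of the 2-furyl boronate, and some borylation at C2. The fallback sets out from 8 and comes back at 12. Compound 8 is borylated as above and the boronate 11 is isolated by short-path chromatography. In parallel, 10 is silylated (TBSCl, imidazole, DMF) to 2-bromo-1,4-bis(tert-butyldimethylsilyloxy)benzene F4. Suzuki coupling of 11 with F4 (Pd(OAc)2, SPhos, K3PO4, THF/H2O, 45 °C) gives (1R)-1-{5-[2,5-bis(tert-butyldimethylsilyloxy)phenyl]furan-3-yl}-4-methylpent-3-en-1-yl (2R)-2-methylbutanoate F5. Desilylation of F5 with Bu4NF buffered with AcOH in THF at 0 °C gives 12.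

**Further compounds**
F1 | step 2 | rac-1-(furan-3-yl)but-3-en-1-ol | C=CCC(O)c1ccoc1
F2 | step 3 | (1R)-1-(furan-3-yl)but-3-en-1-ol | O[C@H](CC=C)c1ccoc1
F3 | step 3 | (1R)-1-(furan-3-yl)but-3-en-1-yl (2R)-2-methylbutanoate | CC[C@@H](C)C(=O)O[C@H](CC=C)c1ccoc1
F4 | step 4 | 2-bromo-1,4-bis(tert-butyldimethylsilyloxy)benzene | CC(C)(C)[Si](C)(C)Oc1ccc(O[Si](C)(C)C(C)(C)C)c(Br)c1
F5 | step 4 | (1R)-1-{5-[2,5-bis(tert-butyldimethylsilyloxy)phenyl]furan-3-yl}-4-methylpent-3-en-1-yl (2R)-2-methylbutanoate | CC[C@@H](C)C(=O)O[C@H](CC=C(C)C)c1coc(-c2cc(O[Si](C)(C)C(C)(C)C)ccc2O[Si](C)(C)C(C)(C)C)c1
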